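**Assumption:** the SMILES is read as 4S,6R,7S,8R (germacrane numbering: ring C1–C10, lactone carbons C11–C13, C14 = acetoxymethyl carbon on C10, C15 = methyl on C4), with C2 and C9 cis on the ring alkene and the ester being the angelate ((Z)-2-methylbut-2-enoate).

## Retrosynthetic overview

1. The target comes from its C6-epimeric alcohol by Mitsunobu esterification with angelic acid (inversion at C6).
2. Both rings close in one flask from an acyclic triene-aldehyde. Ring-closing metathesis forms the 3-(bromomethyl)butenolide (lactone ring first). Its allylchromium derivative then adds through C7 to the C6 aldehyde (ten-membered ring second), setting C7 and C6 relative to C8.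
3. The acyclic precursor carries C8–O as a 2-(bromomethyl)acrylate and C14–O as acetate. The C1=C10 geometry comes from syn cyclocarbonylation of a homopropargylic alcohol (temporary 8,14-lactone), which is then reduced.
4. C8 comes from (R)-epichlorohydrin (alkynylation, then sulfonium ylide homologation to the vinyl carbinol).
5. C4 comes from geraniol by Sharpless epoxidation and C2-selective hydride opening; the alkyne comes from ozonolysis and one-carbon homologation.

## Route

Step 1
Reactants: 1 geraniol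
Product: 2 (2S,3S)-2,3-epoxygeraniol
Conditions: Ti(OiPr)4 (5 mol %), L-(+)-diethyl tartrate (6 mol %), t-BuOOH, 4 Å molecular sieves, CH2Cl2, −20 °C
Reagents that add atoms: tert-butyl hydroperoxide CC(C)(C)OO
Why: Sharpless asymmetric epoxidation, in which the titanium tartrate complex delivers oxygen only to the allylic alcohol alkene and L-(+)-tartrate gives the 2S,3S epoxide, fixing the future C4 centre.

Step 2
Reactants: 2 (2S,3S)-2,3-epoxygeraniol
Product: 3 (3S)-3,7-dimethyloct-6-ene-1,3-diol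
Conditions: NaAlH2(OCH2CH2OMe)2, THF, 0 °C
Reagents that add atoms: none
Why: Alkoxide-directed reductive epoxide opening delivers hydride intramolecularly to C2 of the 2,3-epoxy alcohol, giving the 1,3-diol while the tertiary C–O bond is untouched and stays S.

Step 3
Reactants: 3 (3S)-3,7-dimethyloct-6-ene-1,3-diol
Product: 4 (4S)-2,2,4-trimethyl-4-(4-methylpent-3-en-1-yl)-1,3-dioxane
Conditions: 2,2-dimethoxypropane, PPTS (cat.), CH2Cl2, 25 °C
Reagents that add atoms: 2,2-dimethoxypropane COC(C)(C)OC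
Why: Acid-catalysed transacetalisation protects the primary and tertiary hydroxyls together as a six-membered acetonide without touching the stereocentre.

Step 4
Reactants: 4 (4S)-2,2,4-trimethyl-4-(4-methylpent-3-en-1-yl)-1,3-dioxane
Product: 6 3-[(4S)-2,2,4-trimethyl-1,3-dioxan-4-yl]propanal, via secondary ozonide 5 (not isolated)
Conditions: O3, CH2Cl2, −78 °C; then PPh3, −78 to 25 °C
Reagents that add atoms: ozone [O-][O+]=O
Why: Ozonolysis with reductive work-up cleaves the only alkene to the C1 aldehyde and acetone.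

Step 5
Reactants: 6 3-[(4S)-2,2,4-trimethyl-1,3-dioxan-4-yl]propanal
Product: 7 (4S)-4-(but-3-yn-1-yl)-2,2,4-trimethyl-1,3-dioxane
Conditions: dimethyl (1-diazo-2-oxopropyl)phosphonate, K2CO3, MeOH, 0 to 25 °C
Reagents that add atoms: dimethyl (1-diazo-2-oxopropyl)phosphonate COP(=O)(OC)C(=[N+]=[N-])C(C)=O
Why: Seyferth–Gilbert homologation in its Ohira–Bestmann form converts the aldehyde into the terminal alkyne (C1≡C10) under conditions that leave the acetonide intact.

Step 6
Reactants: 7 (4S)-4-(but-3-yn-1-yl)-2,2,4-trimethyl-1,3-dioxane; 8 (R)-epichlorohydrin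
Product: 10 (2R)-1-chloro-7-[(4S)-2,2,4-trimethyl-1,3-dioxan-4-yl]hept-4-yn-2-ol, via lithium acetylide 9 (not isolated)
Conditions: n-BuLi, THF, −78 °C; BF3·OEt2; then 8, −78 °C
Reagents that add atoms: none
Why: Yamaguchi–Hirao alkynylation, in which the acetylide opens the BF3-activated epoxide at its unsubstituted carbon (future C9), so the C–O stereocentre of 8 is not touched and becomes C8 (R).

Step 7
Reactants: 10 (2R)-1-chloro-7-[(4S)-2,2,4-trimethyl-1,3-dioxan-4-yl]hept-4-yn-2-ol
Product: 12 (3R)-8-[(4S)-2,2,4-trimethyl-1,3-dioxan-4-yl]oct-1-en-5-yn-3-ol, via terminal epoxide 11 (not isolated)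
Conditions: Me3S+ I− (4 equiv), n-BuLi (3.9 equiv), THF, −10 to 25 °C
Reagents that add atoms: trimethylsulfonium iodide C[S+](C)C.[I-]
Why: Base closes the chlorohydrin to the epoxide, dimethylsulfonium methylide opens it at CH2 and the β-oxido sulfonium salt eliminates to the vinyl carbinol (Corey–Chaykovsky-type one-carbon homologation of an epoxide to an allylic alcohol), leaving the carbinol centre untouched.

Step 8
Reactants: 12 (3R)-8-[(4S)-2,2,4-trimethyl-1,3-dioxan-4-yl]oct-1-en-5-yn-3-ol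
Product: 13 (3E,5R)-5-ethenyl-3-{3-[(4S)-2,2,4-trimethyl-1,3-dioxan-4-yl]propylidene}oxolan-2-one
Conditions: PdI2 (5 mol %), PBu3 (10 mol %), CO (7 atm), MeCN, 75 °C
Reagents that add atoms: carbon monoxide [C-]#[O+]
Why: Palladium-catalysed cyclocarbonylation of a homopropargylic alcohol, in which the alkoxycarbonyl–palladium species formed at O8 adds syn across the alkyne and protonolysis retains geometry, so the new carbon (C14) ends trans to C2 and C9 cis to C2 as in the target.

Step 9
Reactants: 13 (3E,5R)-5-ethenyl-3-{3-[(4S)-2,2,4-trimethyl-1,3-dioxan-4-yl]propylidene}oxolan-2-one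
Product: 14 (3R,5E)-5-(hydroxymethyl)-8-[(4S)-2,2,4-trimethyl-1,3-dioxan-4-yl]octa-1,5-dien-3-ol
Conditions: i-Bu2AlH (4 equiv), CH2Cl2, −78 to 0 °C; Rochelle salt work-up
Reagents that add atoms: none
Why: Hydride reduction of the lactone carbonyl (1,2-selective with the aluminium hydride) opens the temporary ring to the C14 primary allylic alcohol and the C8 secondary alcohol without changing alkene geometry or C8.

Step 10
Reactants: 14 (3R,5E)-5-(hydroxymethyl)-8-[(4S)-2,2,4-trimethyl-1,3-dioxan-4-yl]octa-1,5-dien-3-ol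
Product: 15 (2E,4R)-4-hydroxy-2-{3-[(4S)-2,2,4-trimethyl-1,3-dioxan-4-yl]propylidene}hex-5-en-1-yl acetate
Conditions: AcCl (1.05 equiv), 2,4,6-collidine, CH2Cl2, −78 °C
Reagents that add atoms: acetyl chloride CC(Cl)=O
Why: Kinetically selective acylation of the unhindered primary alcohol over the secondary one installs the C14 acetate of the target.

Step 11
Reactants: 15 (2E,4R)-4-hydroxy-2-{3-[(4S)-2,2,4-trimethyl-1,3-dioxan-4-yl]propylidene}hex-5-en-1-yl acetate; 16 2-(bromomethyl)prop-2-enoic acid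
Product: 17 (3R,5E)-5-(acetoxymethyl)-8-[(4S)-2,2,4-trimethyl-1,3-dioxan-4-yl]octa-1,5-dien-3-yl 2-(bromomethyl)prop-2-enoate
Conditions: DCC, DMAP (5 mol %), CH2Cl2, 0 °C
Reagents that add atoms: none
Why: Steglich esterification acylates the C8 hydroxyl with retention (the C–O bond is not broken), the low temperature and low DMAP loading limiting SN2' attack on the allylic bromide.

Step 12
Reactants: 17 (3R,5E)-5-(acetoxymethyl)-8-[(4S)-2,2,4-trimethyl-1,3-dioxan-4-yl]octa-1,5-dien-3-yl 2-(bromomethyl)prop-2-enoate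
Product: 18 (3R,5E,9S)-5-(acetoxymethyl)-9,11-dihydroxy-9-methylundeca-1,5-dien-3-yl 2-(bromomethyl)prop-2-enoate
Conditions: AcOH/THF/H2O (3:1:1), 35 °C
Reagents that add atoms: none
Why: Mild acid hydrolysis removes the acetonide (easily ionised at its tertiary oxygen) while the esters and the allylic bromide survive.

Step 13
Reactants: 18 (3R,5E,9S)-5-(acetoxymethyl)-9,11-dihydroxy-9-methylundeca-1,5-dien-3-yl 2-(bromomethyl)prop-2-enoate
Product: 19 (3R,5E,9S)-5-(acetoxymethyl)-9-hydroxy-9-methyl-11-oxoundeca-1,5-dien-3-yl 2-(bromomethyl)prop-2-enoate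
Conditions: TEMPO (10 mol %), PhI(OAc)2, CH2Cl2, 25 °C
Reagents that add atoms: none
Why: Oxoammonium-mediated oxidation converts only the primary alcohol into the C6 aldehyde and cannot oxidise the tertiary C4 hydroxyl.

Step 14
Reactants: 19 (3R,5E,9S)-5-(acetoxymethyl)-9-hydroxy-9-methyl-11-oxoundeca-1,5-dien-3-yl 2-(bromomethyl)prop-2-enoate
Product: 21 (1(10)E,4S,6S,7R,8R)-14-acetoxy-4,6-dihydroxygermacra-1(10),11(13)-dien-12,8-olide, via bromomethyl butenolide 20 (not isolated)
Conditions: RuCl2(H2IMes)(=CH-C6H4-2-OiPr) (second-generation Hoveyda–Grubbs catalyst, 5 mol %), toluene, 80 °C, 0.01 M; then cannulated over 10 h into CrCl2 (10 equiv), THF, 25 °C, final 0.002 M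
Reagents that add atoms: none
Why: Proposed new method: ring-closing metathesis of the acrylate and vinyl groups first closes the 3-(bromomethyl)butenolide, and divalent chromium then turns its allylic bromide into an allylchromium species that adds through C7 to the C6 aldehyde in an intramolecular Nozaki–Hiyama–Kishi (Barbier-type) allylation, closing the ten-membered ring with allylic transposition to the C11=C13 methylene; C7 is set by attack on the butenolide face opposite the C9 chain (7,8-trans lactone) and C6 by a chair Zimmerman–Traxler transition state in which the ring-locked E-type allyl unit and an equatorial aldehyde chain give the anti (6S) alcohol, the closest known reaction types being the intermolecular chromium-mediated allylation of aldehydes by 3-(bromomethyl)furan-2(5H)-one and the macrocyclic chromium-mediated allylations that close germacranolide rings.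

Step 15
Reactants: 21 (1(10)E,4S,6S,7R,8R)-14-acetoxy-4,6-dihydroxygermacra-1(10),11(13)-dien-12,8-olide; 22 angelic acid
Product: 23 (1(10)E,4S,6R,7S,8R)-14-acetoxy-6-angeloyloxy-4-hydroxygermacra-1(10),11(13)-dien-12,8-olide (CNP0270682.1)
Conditions: PPh3, DIAD, toluene, 0 to 25 °C
Reagents that add atoms: none
Why: Mitsunobu esterification, in which angelate displaces the C6 alkoxyphosphonium ion with SN2 inversion (6S alcohol to 6R ester), the tertiary C4 hydroxyl cannot react and the Z acid is not exposed to an isomerising acyl-transfer catalyst.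

## Compound list

1 | geraniol, (2E)-3,7-dimethylocta-2,6-dien-1-ol | CC(C)=CCC/C(C)=C/CO | starting material
2 | (2S,3S)-2,3-epoxygeraniol | CC(C)=CCC[C@]1(C)O[C@H]1CO | intermediate
3 | (3S)-3,7-dimethyloct-6-ene-1,3-diol | CC(C)=CCC[C@](C)(O)CCO | intermediate
4 | (4S)-2,2,4-trimethyl-4-(4-methylpent-3-en-1-yl)-1,3-dioxane | CC(C)=CCC[C@@]1(C)CCOC(C)(C)O1 | intermediate
5 | 3,3-dimethyl-5-{2-[(4S)-2,2,4-trimethyl-1,3-dioxan-4-yl]ethyl}-1,2,4-trioxolane (secondary ozonide, both epimers at the new acetal carbon) | CC1(C)OOC(CC[C@@]2(C)CCOC(C)(C)O2)O1 | intermediate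
6 | 3-[(4S)-2,2,4-trimethyl-1,3-dioxan-4-yl]propanal | O=CCC[C@@]1(C)CCOC(C)(C)O1 | intermediate
7 | (4S)-4-(but-3-yn-1-yl)-2,2,4-trimethyl-1,3-dioxane | C#CCC[C@@]1(C)CCOC(C)(C)O1 | intermediate
8 | (R)-epichlorohydrin, (2R)-2-(chloromethyl)oxirane | ClC[C@H]1CO1 | starting material
9 | lithium acetylide of 7 | [Li]C#CCC[C@@]1(C)CCOC(C)(C)O1 | intermediate
10 | (2R)-1-chloro-7-[(4S)-2,2,4-trimethyl-1,3-dioxan-4-yl]hept-4-yn-2-ol | ClC[C@H](O)CC#CCC[C@@]1(C)CCOC(C)(C)O1 | intermediate
11 | (2R)-2-{5-[(4S)-2,2,4-trimethyl-1,3-dioxan-4-yl]pent-2-yn-1-yl}oxirane | C1O[C@@H]1CC#CCC[C@@]2(C)CCOC(C)(C)O2 | intermediate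
12 | (3R)-8-[(4S)-2,2,4-trimethyl-1,3-dioxan-4-yl]oct-1-en-5-yn-3-ol | C=C[C@H](O)CC#CCC[C@@]1(C)CCOC(C)(C)O1 | intermediate
13 | (3E,5R)-5-ethenyl-3-{3-[(4S)-2,2,4-trimethyl-1,3-dioxan-4-yl]propylidene}oxolan-2-one | C=C[C@H]1C/C(=C\CC[C@@]2(C)CCOC(C)(C)O2)C(=O)O1 | intermediate
14 | (3R,5E)-5-(hydroxymethyl)-8-[(4S)-2,2,4-trimethyl-1,3-dioxan-4-yl]octa-1,5-dien-3-ol | C=C[C@H](O)C/C(CO)=C\CC[C@@]1(C)CCOC(C)(C)O1 | intermediate
15 | (2E,4R)-4-hydroxy-2-{3-[(4S)-2,2,4-trimethyl-1,3-dioxan-4-yl]propylidene}hex-5-en-1-yl acetate | C=C[C@H](O)C/C(COC(C)=O)=C\CC[C@@]1(C)CCOC(C)(C)O1 | intermediate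
16 | 2-(bromomethyl)prop-2-enoic acid | C=C(CBr)C(=O)O | starting material
17 | (3R,5E)-5-(acetoxymethyl)-8-[(4S)-2,2,4-trimethyl-1,3-dioxan-4-yl]octa-1,5-dien-3-yl 2-(bromomethyl)prop-2-enoate | C=C[C@H](OC(=O)C(=C)CBr)C/C(COC(C)=O)=C\CC[C@@]1(C)CCOC(C)(C)O1 | intermediate
18 | (3R,5E,9S)-5-(acetoxymethyl)-9,11-dihydroxy-9-methylundeca-1,5-dien-3-yl 2-(bromomethyl)prop-2-enoate | C=C[C@H](OC(=O)C(=C)CBr)C/C(COC(C)=O)=C\CC[C@](C)(O)CCO | intermediate
19 | (3R,5E,9S)-5-(acetoxymethyl)-9-hydroxy-9-methyl-11-oxoundeca-1,5-dien-3-yl 2-(bromomethyl)prop-2-enoate | C=C[C@H](OC(=O)C(=C)CBr)C/C(COC(C)=O)=C\CC[C@](C)(O)CC=O | intermediate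
20 | (2E,6S)-2-{[(2R)-4-(bromomethyl)-5-oxo-2,5-dihydrofuran-2-yl]methyl}-6-hydroxy-6-methyl-8-oxooct-2-en-1-yl acetate | BrCC1=C[C@@H](C/C(COC(C)=O)=C\CC[C@](C)(O)CC=O)OC1=O | intermediate
21 | (1(10)E,4S,6S,7R,8R)-14-acetoxy-4,6-dihydroxygermacra-1(10),11(13)-dien-12,8-olide (C2 and C9 cis on the ring alkene; trans-fused lactone) | C=C1C(=O)O[C@@H]2C/C(COC(C)=O)=C\CC[C@](C)(O)C[C@H](O)[C@@H]12 | intermediate
22 | angelic acid, (2Z)-2-methylbut-2-enoic acid | C/C=C(/C)C(=O)O | starting material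
23 | (1(10)E,4S,6R,7S,8R)-14-acetoxy-6-angeloyloxy-4-hydroxygermacra-1(10),11(13)-dien-12,8-olide, CNP0270682.1 | C=C1C(=O)O[C@@H]2C/C(COC(C)=O)=C\CC[C@](C)(O)C[C@@H](OC(=O)/C(C)=C\C)[C@@H]12 | target

## Step count and risks

Total step count: 15. Longest linear sequence: 15 steps (1 to 23); compounds 8, 16 and 22 are used as purchased.

**Step 14 (two-ring closure).** The ten-membered ring closure through a butenolide-derived allylchromium has no direct precedent, and both the 7,8-trans fusion and the 6S outcome rest on transition-state arguments. The fallback sets out from 20, obtained by running the metathesis alone and isolating it. Bromide is exchanged for tin with Bu3SnSnBu3 and Pd2(dba)3 in THF to give the allylstannane (2E,6S)-6-hydroxy-6-methyl-8-oxo-2-({(2R)-5-oxo-4-[(tributylstannyl)methyl]-2,5-dihydrofuran-2-yl}methyl)oct-2-en-1-yl acetate F1. Treating this with BF3·OEt2 in CH2Cl2 at −78 °C under high dilution closes the ring through an open, Lewis-acid-mediated SE2' transition state, which is syn-selective and should give the 6R alcohol (1(10)E,4S,6R,7R,8R)-14-acetoxy-4,6-dihydroxygermacra-1(10),11(13)-dien-12,8-olide F2. Yamaguchi acylation of this alcohol with 22 (2,4,6-trichlorobenzoyl chloride, Et3N, toluene, 80 °C, retention at C6) comes back to the route at 23. If the chromium closure itself gives the 6R alcohol, that product is the same compound and takes the same acylation.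

**Step 15 (Mitsunobu inversion).** The hindered medium-ring alcohol may eliminate towards C5=C6 or C6=C7, or the angelate may isomerise to the tiglate. The fallback sets out from 21. Dess–Martin periodinane buffered with NaHCO3 gives the ketone (1(10)E,4S,7S,8R)-14-acetoxy-4-hydroxy-6-oxogermacra-1(10),11(13)-dien-12,8-olide F3. Reduction with Me4N[BH(OAc)3] in MeCN/AcOH at −30 °C delivers hydride intramolecularly from boron bound to the C4 hydroxyl (Evans–Saksena 1,3-anti reduction) and gives the 6R alcohol (1(10)E,4S,6R,7R,8R)-14-acetoxy-4,6-dihydroxygermacra-1(10),11(13)-dien-12,8-olide F4, which is the same structure as F2. Yamaguchi acylation with 22 then comes back to the route at 23.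

**Step 8 (cyclocarbonylation).** An internal alkyne carrying an allylic alcohol and an acid-sensitive acetonide may carbonylate slowly or ionise under the acidic catalyst system. The fallback sets out from 12. Neat (HMe2Si)2NH gives the silyl ether (4S)-4-{(6R)-6-[(dimethylsilyl)oxy]oct-7-en-3-yn-1-yl}-2,2,4-trimethyl-1,3-dioxane F5. Pt2[(CH2=CHSiMe2)2O]3 (0.5 mol %) in THF effects 5-exo-dig syn intramolecular hydrosilylation to (3E,5R)-5-ethenyl-2,2-dimethyl-3-{3-[(4S)-2,2,4-trimethyl-1,3-dioxan-4-yl]propylidene}-1,2-oxasilolane F6. N-Iodosuccinimide in MeCN replaces silicon by iodine with retention to give (3R,5E)-5-iodo-8-[(4S)-2,2,4-trimethyl-1,3-dioxan-4-yl]octa-1,5-dien-3-ol F7. Carbonylative lactonisation of this iodide with Pd(PPh3)4, CO (1 atm) and K2CO3 in THF at 50 °C comes back to the route at 13.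

## Further compounds

F1 | step 14 | (2E,6S)-6-hydroxy-6-methyl-8-oxo-2-({(2R)-5-oxo-4-[(tributylstannyl)methyl]-2,5-dihydrofuran-2-yl}methyl)oct-2-en-1-yl acetate | CCCC[Sn](CCCC)(CCCC)CC1=C[C@@H](C/C(COC(C)=O)=C\CC[C@](C)(O)CC=O)OC1=O
F2 | step 14 | (1(10)E,4S,6R,7R,8R)-14-acetoxy-4,6-dihydroxygermacra-1(10),11(13)-dien-12,8-olide | C=C1C(=O)O[C@@H]2C/C(COC(C)=O)=C\CC[C@](C)(O)C[C@@H](O)[C@@H]12
F3 | step 15 | (1(10)E,4S,7S,8R)-14-acetoxy-4-hydroxy-6-oxogermacra-1(10),11(13)-dien-12,8-olide | C=C1C(=O)O[C@@H]2C/C(COC(C)=O)=C\CC[C@](C)(O)CC(=O)[C@@H]12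
F4 | step 15 | (1(10)E,4S,6R,7R,8R)-14-acetoxy-4,6-dihydroxygermacra-1(10),11(13)-dien-12,8-olide | C=C1C(=O)O[C@@H]2C/C(COC(C)=O)=C\CC[C@](C)(O)C[C@@H](O)[C@@H]12
F5 | step 8 | (4S)-4-{(6R)-6-[(dimethylsilyl)oxy]oct-7-en-3-yn-1-yl}-2,2,4-trimethyl-1,3-dioxane | C=C[C@H](O[SiH](C)C)CC#CCC[C@@]1(C)CCOC(C)(C)O1
F6 | step 8 | (3E,5R)-5-ethenyl-2,2-dimethyl-3-{3-[(4S)-2,2,4-trimethyl-1,3-dioxan-4-yl]propylidene}-1,2-oxasilolane | C=C[C@H]1C/C(=C\CC[C@@]2(C)CCOC(C)(C)O2)[Si](C)(C)O1
F7 | step 8 | (3R,5E)-5-iodo-8-[(4S)-2,2,4-trimethyl-1,3-dioxan-4-yl]octa-1,5-dien-3-ol | C=C[C@H](O)C/C(I)=C\CC[C@@]1(C)CCOC(C)(C)O1
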